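(The earlier runs and the new flask were generated by integration for substances that don't exist; noise was put on by code.)

The product in the winter run creeps from 9.3% after 8.00 min to 12.4% after 50.0 min, while the spring run shows 32.7% after 6.00 min on 2.31 times the enzyme, so the product read there grew by a larger ratio than the enzyme, and the quick number you asked for has to start from that. You will see that the winter charge of enzyme, 6.50 µM, matches the impurity at 6.5 µM, which reads as a poison taking enzyme one for one, with the impurity as limiting reagent in your flask, where enzyme is charged above it.

all flasks: substrate 0.050 M; impurity 6.5 µM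
- winter: enzyme 0.013 mol%; run made earlier
- spring: enzyme 0.03 mol%; run made earlier
- flask: enzyme 0.02 mol%

| run | time / min | product / % | substrate / % |
|---|---|---|---|
| winter | 4.00 | 8.4 | 91.9 |
| winter | 8.00 | 9.3 | 91.1 |
| winter | 20.0 | 10.4 | 88.8 |
| winter | 50.0 | 12.4 | 89.0 |
| spring | 6.00 | 32.7 | 67.1 |
| spring | 15.0 | 48.3 | 50.9 |
| spring | 30.0 | 62.7 | 36.1 |
| spring | 50.0 | 75.1 | 25.4 |

(standard deviation of a reading: 0.5 percentage points)

- apparent order in enzyme when 10% of the substrate are converted (percent change of the rate of making product for one percent more enzyme charged)
- factor on the rate of making product when 10% of the substrate are converted if enzyme is charged twice over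

In your flask the charge of 10.0 µM then leaves 3.50 µM of surviving enzyme, the charge less the impurity, against 8.50 µM in the spring run. At a fixed conversion, with the poisoning over, the rate goes with that survivor, so I commit to an order equal to charge over survivor, 2.86, and, for twice the charge, to a factor of 3.86.

The forecast stands lower, at 2 (range 1.2 to 3) and at 3.2 (range 2.3 to 4.3), and it has the flask reach the mark “with poisoning nearly finished”.

The flask gives an order of 2.8 and a factor of 3.76.

    substrate + enzyme → product + enzyme, rate k1*[substrate]*[enzyme]/(1 + ([substrate]/Km1) + ([product]/Kp1)) (39.0 mM, 0.890 mM, k = 5.30 × 10⁶ M⁻¹ h⁻¹)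
    enzyme + impurity → spent catalyst (k = 11000 M⁻¹ s⁻¹)

With the impurity as charged, enzyme is lost at 4.3 min⁻¹ per enzyme, a time of 0.233 min, shorter than the 1.29 min the flask takes to convert 10% of the substrate. At that moment the flask holds 36.2% of its catalyst as enzyme and 63.8% as spent catalyst, beside a surviving share of 35.0% from the charges. With twice the enzyme the survivor is 13.5 µM, and the factor on the rate is 3.76. At 200 min the spent catalyst in the flask stands at 65.0% of the catalyst.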